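The noon run at 10.0 min still holds 11.8% of its J, and the balance puts 5.20 mM of the charge in X, which leaves cG at 1.20 mM of the 6.4 mM charged.

| flask | J | G | remark | time |
|---|---|---|---|---|
| spring | 20 mM | 4.5 mM | run made earlier |  |
| noon | 20 mM | 6.4 mM | run made earlier |  |
| dusk | 20 mM | 9.7 mM | run made earlier |  |
| north-east | 20 mM | 4.00 mM |  | 20 min |
| south-west | 20 mM | 6.00 mM |  | 20 min |
| north | 20 mM | 9.00 mM |  | 20 min |

| run | time / min | D / % | Q / % | J / % |
|---|---|---|---|---|
| spring | 2.50 | 30.7 | 10.0 | 46.6 |
| spring | 5.00 | 29.7 | 25.9 | 27.4 |
| spring | 8.00 | 22.6 | 41.5 | 17.5 |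
| spring | 10.0 | 18.9 | 49.8 | 12.9 |
| noon | 0.833 | 16.2 | 1.8 | 71.6 |
| noon | 2.00 | 27.0 | 7.1 | 49.9 |
| noon | 4.00 | 29.5 | 18.9 | 30.4 |
| noon | 10.0 | 17.0 | 45.2 | 11.8 |
| dusk | 1.33 | 21.7 | 3.3 | 55.5 |
| dusk | 4.00 | 26.5 | 17.5 | 25.1 |
| dusk | 6.00 | 22.3 | 27.1 | 16.5 |
| dusk | 10.0 | 14.5 | 39.6 | 8.5 |

(standard deviation of a reading: 0.3 percentage points)

- what is said of Q includes Z
- Z is a solid; its amount is given per volume of the solution
- what may be going on: J <-> D; D <-> Q; J + G -> X; Z <-> Q

* which of these there is most of at the end, counted by the J in it, north-east (J / D / Q)
* which of these there is most of at the end, counted by the J in it, south-west (J / D / Q)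
* which of these there is most of at the end, counted by the J in it, north (J / D / Q)
* the largest of these amounts at the end, in percent of the J charged, north-east
* the largest of these amounts at the end, in percent of the J charged, south-west
* the largest of these amounts at the end, in percent of the J charged, north

Two amounts matter here: the cG in the flask and a crossing amount. J leaves in two ways, to D, a step that may run back, and to X in proportion to cJ times cG. Taking the net flow to D as proportional to cJ, as a working picture, the J lost equals the X formed plus the crossing amount times the logarithm of cG charged over cG left. The noon reading then gives 7.43 mM as the crossing amount, an average over that run and not a value for the first moment: the cG at which, in this picture, J goes net to D as fast as to X. Its ratio to cG is a selectivity factor. Held against the cG charged, this average is 1.86 times it in north-east, 1.24 times it in south-west and 0.826 times it in north, where the charge of G is larger than the average.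

My own reckoning takes, as an approximation, the whole charge of J as lost by the end and solves for the cG left by going round twice. In north-east, counting all G as used gives 0.465 mM left. Putting that back gives 0.436 mM, so X is 17.8% of the J charged. The same two rounds give 26.0% in south-west and 37.2% in north.

The forecast, on its own grounds, puts X at about 19, 27 and 38%, figures that differ from mine, and holds that “The missing balance gives X, which is limited by G”. It names Q as the largest in all three flasks, at 70%, 62% and 53%.

    J ⇌ D (K = 2.40, k = 0.00450 s⁻¹)
    D ⇌ Q (K = 0.600, k = 0.00420 s⁻¹)
    J + G → X (k = 0.430 L mol⁻¹ s⁻¹)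
    Z ⇌ Q, rate k4*(cs4 - [Q]) while solid is left; crystals form when [Q] > cs4 (solubility = 0.600 mM, k = 0.270 s⁻¹)

The flasks give Q in all three, at 68.9% in north-east, 62.0% in south-west and 52.5% in north, where X stands at 37.5%. At that end of north, cG is 1.49 mM, so the noon average of the crossing amount is 4.99 times the cG left, against 0.826 times the cG charged. South-west read at 5.0 min has 25% of its J left. Two rounds with the same crossing amount leave cG at 1.41 mM, which is X at 22.9%, and that flask holds X at 21.6%.

All runs were generated by integration for an exercise; the scatter is artificial.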